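The cyclohexanone ring (C1–C5, C10; labdane numbering) is disconnected at C4–C5. Its 3-keto-4-methyl-4-(oxymethyl) array next to ring-fusion C5 is the signature of a semipinacol shift. In one operation, Lewis acid opening of a 2-methyloxiranyl carbinol enlarges a cyclopentane (C1, C2, C3, C5, C10) to this ring and creates the C3 ketone, the C4 quaternary stereocentre and the free hydroxymethyl group. The precursor is a cis-hydrindanol carrying the epoxide on C3, the C8 exocyclic methylene and a C9 vinyl group. It comes from an asymmetric conjugate addition to 3-methylcyclopentenone and a Pd-catalysed enyne cycloisomerisation. The vinyl group is finally extended by B-alkyl Suzuki coupling.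

Key step: step 7

Remark: the target is taken exactly as drawn, i.e. a cis-fused decalin with H-5, CH3-10, the C9 side chain and the C4 methyl on one face and CH2OAc on the other; labdane numbering (C17 = exocyclic methylene carbon, C11–C16 = side chain) is used for all intermediates.

Step 1
Reactants: 1 4-(trimethylsilyl)but-3-yn-1-ol
Product: 2 4-(trimethylsilyl)but-3-yn-1-yl trifluoromethanesulfonate
Conditions: Tf2O, pyridine, CH2Cl2, −78 → −20 °C; cold filtration through silica (pentane), used at once
Reagents that add atoms: trifluoromethanesulfonic anhydride, O=S(=O)(OS(=O)(=O)C(F)(F)F)C(F)(F)F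
Why: O-sulfonylation of the primary alcohol gives a primary triflate, an SN2 electrophile reactive enough to alkylate a hindered ketone enolate at low temperature before elimination to the enyne sets in; no stereocentre is formed.

Step 2
Reactants: 3 3-methylcyclopent-2-en-1-one; 4 propyne
Product: 7 trimethyl({(3R)-3-methyl-3-[(1E)-prop-1-en-1-yl]cyclopent-1-en-1-yl}oxy)silane, via alkenylalane 5 (not isolated), via aluminium enolate 6 (not isolated)
Conditions: 4, DIBAL-H, hexane, 55 °C (sealed); then 3, Cu(OTf)2 (5 mol %), chiral sulfonate-bridged NHC–Ag(I) complex (2.5 mol %), THF, −78 °C; then TMSOTf, −78 → 0 °C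
Reagents that add atoms: trimethylsilyl trifluoromethanesulfonate, C[Si](C)(C)OS(=O)(=O)C(F)(F)F
Why: syn-hydroalumination gives the (E)-alkenylalane, whose alkenyl group is transferred in a copper-catalysed asymmetric conjugate addition to the β-methyl enone, the chiral NHC–Cu complex selecting the enone face so that the quaternary centre (later C10) is set as shown, and O-silylation of the aluminium enolate fixes the enolate regiochemistry towards the later C5.

Step 3
Reactants: 7 trimethyl({(3R)-3-methyl-3-[(1E)-prop-1-en-1-yl]cyclopent-1-en-1-yl}oxy)silane; 2 4-(trimethylsilyl)but-3-yn-1-yl trifluoromethanesulfonate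
Product: 10 (2R,3R)-2-(but-3-yn-1-yl)-3-methyl-3-[(1E)-prop-1-en-1-yl]cyclopentan-1-one, via lithium enolate 8 (not isolated), via silylalkyne ketone 9 (not isolated)
Conditions: MeLi, THF, 0 °C; then 2, −78 → −30 °C; then TBAF, AcOH, 0 °C
Reagents that add atoms: none
Why: methyllithium cleaves the silyl enol ether to the regiodefined lithium enolate, which should be C-alkylated (SN2) by the primary triflate with the electrophile entering anti to the larger propenyl group (2R; this α-keto centre is correctable, the minor epimer being separable and re-equilibrated), and buffered fluoride then removes the alkynyl silyl group without epimerisation.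

Step 4
Reactants: 10 (2R,3R)-2-(but-3-yn-1-yl)-3-methyl-3-[(1E)-prop-1-en-1-yl]cyclopentan-1-one
Product: 12 (3aR,4S,7aS)-4-ethenyl-3a-methyl-5-methylideneoctahydro-1H-inden-1-one, via trans-fused ketone 11 (not isolated)
Conditions: Pd(OAc)2 (5 mol %), N,N′-bis(benzylidene)ethylenediamine (5 mol %), PhH, 60 °C; then DBU (0.2 equiv), rt
Reagents that add atoms: none
Why: palladium-catalysed Alder-ene cycloisomerisation of the 1,7-enyne (alkyne hydropalladation, 6-exo carbopalladation of the propenyl group, β-hydride elimination from its methyl group) should form the C8–C9 bond, the C8=C17 methylene and the C9 vinyl group in one event, the trans-disposed tether allowing only a chair-like transition state with the alkene equatorial and the angular methyl axial so that C9 is set with vinyl cis to that methyl, after which DBU epimerises C5 next to the ketone to the more stable cis-fused hydrindanone.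

Step 5
Reactants: 12 (3aR,4S,7aS)-4-ethenyl-3a-methyl-5-methylideneoctahydro-1H-inden-1-one
Product: 13 (1R,3aR,4S,7aS)-4-ethenyl-3a-methyl-5-methylidene-1-(prop-1-en-2-yl)octahydro-1H-inden-1-ol
Conditions: isopropenylmagnesium bromide, anhydrous CeCl3, THF, −78 → 0 °C
Reagents that add atoms: isopropenylmagnesium bromide, CC(=C)[Mg]Br
Why: 1,2-addition of the weakly basic organocerium reagent to the enolisable ketone should take place from the convex face of the cis-hydrindanone, anti to C6 of the six-membered ring, which sets C3 with the hydroxyl on the concave face (1R).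

Step 6
Reactants: 13 (1R,3aR,4S,7aS)-4-ethenyl-3a-methyl-5-methylidene-1-(prop-1-en-2-yl)octahydro-1H-inden-1-ol
Product: 14 (1R,3aR,4S,7aS)-4-ethenyl-3a-methyl-5-methylidene-1-[(2S)-2-methyloxiran-2-yl]octahydro-1H-inden-1-ol
Conditions: VO(acac)2 (5 mol %), t-BuOOH (decane), CH2Cl2, 0 °C
Reagents that add atoms: tert-butyl hydroperoxide, CC(C)(C)OO
Why: vanadium-catalysed hydroxyl-directed epoxidation touches only the allylic isopropenyl double bond, and oxygen should be delivered from the hydroxyl side in the rotamer that places the less substituted C2, not C5, next to the vinylic methyl (minimised A(1,2) strain), which sets the oxirane carbon (2S) and leaves its oxygen anti to the C3–C5 bond.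

Step 7
Reactants: 14 (1R,3aR,4S,7aS)-4-ethenyl-3a-methyl-5-methylidene-1-[(2S)-2-methyloxiran-2-yl]octahydro-1H-inden-1-ol
Product: 15 (1R,4aS,5S,8aS)-5-ethenyl-1-(hydroxymethyl)-1,4a-dimethyl-6-methylideneoctahydronaphthalen-2(1H)-one
Conditions: BF3·OEt2 (0.3 equiv), CH2Cl2, −78 °C; then Et3N, sat. NaHCO3
Reagents that add atoms: none
Why: BF3 coordinates the oxirane oxygen, the tertiary C4–O bond ionises and, in concert, the antiperiplanar C3–C5 bond of the cyclopentanol migrates to C4 while the carbinol oxygen becomes the C3 carbonyl, so that C4 is inserted between C3 and C5 and the five-membered ring (C1, C2, C3, C5, C10) becomes the six-membered ring (C1–C5, C10). The closest known reaction type is the Lewis-acid semipinacol rearrangement of tertiary 2,3-epoxy alcohols with ring expansion of 1-(oxiran-2-yl)cycloalkanols (Suzuki–Tsuchihashi-type 1,2-shift). No ring is closed by cyclisation: the six-membered ring arises by a suprafacial 1,2-alkyl shift with retention at the migrating C5, which carries the cis ring fusion over unchanged. The new quaternary stereocentre C4 is set by the oxirane configuration, because C5 enters anti to the leaving oxygen (inversion at C4), placing the C4 methyl on the face of H-5 and CH3-10 and the hydroxymethyl on the opposite face. The step needs migration of C5 and not of C2, which is secured by the higher migratory aptitude of the more substituted ring-fusion carbon and by the epoxide being formed with its oxygen already anti to C3–C5; it also needs the isolated 1,4-diene to stay untouched, which the sub-stoichiometric Lewis acid at −78 °C secures.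

Step 8
Reactants: 15 (1R,4aS,5S,8aS)-5-ethenyl-1-(hydroxymethyl)-1,4a-dimethyl-6-methylideneoctahydronaphthalen-2(1H)-one
Product: 16 [(1R,4aS,5S,8aS)-5-ethenyl-1,4a-dimethyl-6-methylidene-2-oxodecahydronaphthalen-1-yl]methyl acetate
Conditions: Ac2O, pyridine, DMAP (cat.), CH2Cl2, 0 °C → rt
Reagents that add atoms: acetic anhydride, CC(=O)OC(C)=O
Why: DMAP-catalysed acylation of the primary alcohol should proceed without touching the ketone or the alkenes and also protects the β-hydroxy ketone against retro-aldol loss of formaldehyde in the basic last step; no stereocentre is affected.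

Step 9
Reactants: 17 but-2-ynoic acid
Product: 18 (2Z)-3-iodobut-2-enoic acid
Conditions: NaI, AcOH, 110 °C
Reagents that add atoms: sodium iodide, [Na+].[I-]
Why: conjugate anti-hydroiodination of the ynoic acid (iodide adds to C3, protonation at C2 trans to iodine) should give the (Z)-β-iodo acid, which fixes the later C13=C14 geometry.

Step 10
Reactants: 16 [(1R,4aS,5S,8aS)-5-ethenyl-1,4a-dimethyl-6-methylidene-2-oxodecahydronaphthalen-1-yl]methyl acetate; 18 (2Z)-3-iodobut-2-enoic acid
Product: 20 (2Z)-5-[(1S,4aS,5R,8aR)-5-(acetoxymethyl)-5,8a-dimethyl-2-methylidene-6-oxodecahydronaphthalen-1-yl]-3-methylpent-2-enoic acid, via alkylborane 19 (not isolated)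
Conditions: disiamylborane (from BH3·THF and 2-methylbut-2-ene), THF, 0 °C; then 18, Cs2CO3, H2O, Pd(dppf)Cl2 (5 mol %), AsPh3, DMF, rt → 40 °C; acidify to pH 3
Reagents that add atoms: none
Why: the hindered dialkylborane should hydroborate the monosubstituted vinyl group anti-Markovnikov much faster than the 1,1-disubstituted exocyclic alkene or the α-quaternary ketone, and the primary alkylborane then undergoes B-alkyl Suzuki–Miyaura coupling with the vinyl iodide (as its caesium carboxylate) with retention of the Z geometry, forming C12–C13 and completing the side chain.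

Compound list
1 | 4-(trimethylsilyl)but-3-yn-1-ol | C[Si](C)(C)C#CCCO | starting material
2 | 4-(trimethylsilyl)but-3-yn-1-yl trifluoromethanesulfonate | C[Si](C)(C)C#CCCOS(=O)(=O)C(F)(F)F | intermediate
3 | 3-methylcyclopent-2-en-1-one | CC1=CC(=O)CC1 | starting material
4 | propyne | CC#C | starting material
5 | diisobutyl[(1E)-prop-1-en-1-yl]alumane | C/C=C/[Al](CC(C)C)CC(C)C | intermediate
6 | diisobutylaluminium (3R)-3-methyl-3-[(1E)-prop-1-en-1-yl]cyclopent-1-en-1-olate | CC(C)C[Al](CC(C)C)OC1=C[C@@](C)(/C=C/C)CC1 | intermediate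
7 | trimethyl({(3R)-3-methyl-3-[(1E)-prop-1-en-1-yl]cyclopent-1-en-1-yl}oxy)silane | C[Si](C)(C)OC1=C[C@@](C)(/C=C/C)CC1 | intermediate
8 | lithium (3R)-3-methyl-3-[(1E)-prop-1-en-1-yl]cyclopent-1-en-1-olate | [Li]OC1=C[C@@](C)(/C=C/C)CC1 | intermediate
9 | (2R,3R)-3-methyl-3-[(1E)-prop-1-en-1-yl]-2-[4-(trimethylsilyl)but-3-yn-1-yl]cyclopentan-1-one | C[Si](C)(C)C#CCC[C@H]1C(=O)CC[C@]1(C)/C=C/C | intermediate
10 | (2R,3R)-2-(but-3-yn-1-yl)-3-methyl-3-[(1E)-prop-1-en-1-yl]cyclopentan-1-one | C#CCC[C@H]1C(=O)CC[C@]1(C)/C=C/C | intermediate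
11 | (3aR,4S,7aR)-4-ethenyl-3a-methyl-5-methylideneoctahydro-1H-inden-1-one (trans-fused) | C=C1CC[C@@H]2[C@](C)(CCC2=O)[C@H]1C=C | intermediate
12 | (3aR,4S,7aS)-4-ethenyl-3a-methyl-5-methylideneoctahydro-1H-inden-1-one (cis-fused) | C=C1CC[C@H]2[C@](C)(CCC2=O)[C@H]1C=C | intermediate
13 | (1R,3aR,4S,7aS)-4-ethenyl-3a-methyl-5-methylidene-1-(prop-1-en-2-yl)octahydro-1H-inden-1-ol | C=C1CC[C@H]2[C@](C)(CC[C@]2(O)C(C)=C)[C@H]1C=C | intermediate
14 | (1R,3aR,4S,7aS)-4-ethenyl-3a-methyl-5-methylidene-1-[(2S)-2-methyloxiran-2-yl]octahydro-1H-inden-1-ol | C=C1CC[C@H]2[C@](C)(CC[C@]2(O)[C@]3(C)CO3)[C@H]1C=C | intermediate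
15 | (1R,4aS,5S,8aS)-5-ethenyl-1-(hydroxymethyl)-1,4a-dimethyl-6-methylideneoctahydronaphthalen-2(1H)-one | C=C1CC[C@H]2[C@](C)(CCC(=O)[C@@]2(C)CO)[C@H]1C=C | intermediate
16 | [(1R,4aS,5S,8aS)-5-ethenyl-1,4a-dimethyl-6-methylidene-2-oxodecahydronaphthalen-1-yl]methyl acetate | C=C1CC[C@H]2[C@](C)(CCC(=O)[C@@]2(C)COC(C)=O)[C@H]1C=C | intermediate
17 | but-2-ynoic acid | CC#CC(=O)O | starting material
18 | (2Z)-3-iodobut-2-enoic acid | C/C(I)=C/C(=O)O | intermediate
19 | [(1R,4aR,5S,8aS)-5-{2-[bis(3-methylbutan-2-yl)boranyl]ethyl}-1,4a-dimethyl-6-methylidene-2-oxodecahydronaphthalen-1-yl]methyl acetate | C=C1CC[C@H]2[C@](C)(CCC(=O)[C@@]2(C)COC(C)=O)[C@H]1CCB(C(C)C(C)C)C(C)C(C)C | intermediate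
20 | (2Z)-5-[(1S,4aS,5R,8aR)-5-(acetoxymethyl)-5,8a-dimethyl-2-methylidene-6-oxodecahydronaphthalen-1-yl]-3-methylpent-2-enoic acid | C=C1CC[C@H]2[C@](C)(CCC(=O)[C@@]2(C)COC(C)=O)[C@H]1CC/C(C)=C\C(=O)O | target

Total step count: 10
Longest linear sequence: 8 steps (3 → 20 through steps 2–8 and 10)

Steps most likely to fail

Step 4 (enyne cycloisomerisation). What may go wrong: oligomerisation of the terminal alkyne, sluggish closure of the six-membered ring onto the hindered propenyl group, or β-hydride loss from C9 instead of the methyl group, which would give the conjugated diene. The fallback sets out from 10 and comes back at 12. Markovnikov hydroiodination of the alkyne (NaI, Me3SiCl, H2O, MeCN) would give the vinyl iodide (2R,3R)-2-(3-iodobut-3-en-1-yl)-3-methyl-3-[(1E)-prop-1-en-1-yl]cyclopentan-1-one F1. An intramolecular 6-exo Heck reaction (Pd(OAc)2, PPh3, Ag2CO3, MeCN, 70 °C), in which the alkenylpalladium iodide adds across the propenyl group and the hydride is lost from the methyl group, followed by DBU, would then lead to 12.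

Step 3 (enolate alkylation). What may go wrong: O-alkylation by the hard triflate, or proton exchange between product and the hindered enolate, with loss of regiocontrol and dialkylation. The fallback sets out from 7 and comes back at 10. A Mannich reaction of 7 with N,N-dimethylmethyleneiminium iodide would give the β-amino ketone (2S,3R)-2-[(dimethylamino)methyl]-3-methyl-3-[(1E)-prop-1-en-1-yl]cyclopentan-1-one F2. Quaternisation and elimination (MeI, then DBU) would give the α-methylene ketone (3R)-3-methyl-2-methylidene-3-[(1E)-prop-1-en-1-yl]cyclopentan-1-one F3. TiCl4-promoted conjugate propargylation with allenyl(tributyl)stannane (SE2′), followed by separation of the C2 epimers, would give 10.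

Step 10 (hydroboration and cross-coupling). What may go wrong: the free carboxylate may bind boron or palladium so that transmetallation of the hindered dialkylborane stalls, and protodeboronation or hydrolysis of the acetate by the aqueous base takes over. The fallback sets out from 16 and comes back at 20. The borane 19 would be oxidised (NaBO3·4H2O) to the alcohol [(1R,4aR,5S,8aS)-5-(2-hydroxyethyl)-1,4a-dimethyl-6-methylidene-2-oxodecahydronaphthalen-1-yl]methyl acetate F4 and converted (I2, PPh3, imidazole) into the iodide [(1R,4aR,5S,8aS)-5-(2-iodoethyl)-1,4a-dimethyl-6-methylidene-2-oxodecahydronaphthalen-1-yl]methyl acetate F5. Zinc insertion (Zn dust, DMA) would give the alkylzinc iodide {2-[(1S,4aS,5R,8aR)-5-(acetoxymethyl)-5,8a-dimethyl-2-methylidene-6-oxodecahydronaphthalen-1-yl]ethyl}(iodo)zinc F6. This would be coupled under base-free Negishi conditions (PdCl2(dppf), THF/DMA) with 2-(trimethylsilyl)ethyl (2Z)-3-iodobut-2-enoate F7 (from 18, 2-(trimethylsilyl)ethanol, DCC, DMAP) to give the ester 2-(trimethylsilyl)ethyl (2Z)-5-[(1S,4aS,5R,8aR)-5-(acetoxymethyl)-5,8a-dimethyl-2-methylidene-6-oxodecahydronaphthalen-1-yl]-3-methylpent-2-enoate F8. TASF in DMF would then release 20 with the acetate intact.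

Further compounds
F1 | step 4 | (2R,3R)-2-(3-iodobut-3-en-1-yl)-3-methyl-3-[(1E)-prop-1-en-1-yl]cyclopentan-1-one | C=C(I)CC[C@H]1C(=O)CC[C@]1(C)/C=C/C
F2 | step 3 | (2S,3R)-2-[(dimethylamino)methyl]-3-methyl-3-[(1E)-prop-1-en-1-yl]cyclopentan-1-one | CN(C)C[C@H]1C(=O)CC[C@]1(C)/C=C/C
F3 | step 3 | (3R)-3-methyl-2-methylidene-3-[(1E)-prop-1-en-1-yl]cyclopentan-1-one | C=C1C(=O)CC[C@]1(C)/C=C/C
F4 | step 10 | [(1R,4aR,5S,8aS)-5-(2-hydroxyethyl)-1,4a-dimethyl-6-methylidene-2-oxodecahydronaphthalen-1-yl]methyl acetate | C=C1CC[C@H]2[C@](C)(CCC(=O)[C@@]2(C)COC(C)=O)[C@H]1CCO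
F5 | step 10 | [(1R,4aR,5S,8aS)-5-(2-iodoethyl)-1,4a-dimethyl-6-methylidene-2-oxodecahydronaphthalen-1-yl]methyl acetate | C=C1CC[C@H]2[C@](C)(CCC(=O)[C@@]2(C)COC(C)=O)[C@H]1CCI
F6 | step 10 | {2-[(1S,4aS,5R,8aR)-5-(acetoxymethyl)-5,8a-dimethyl-2-methylidene-6-oxodecahydronaphthalen-1-yl]ethyl}(iodo)zinc | C=C1CC[C@H]2[C@](C)(CCC(=O)[C@@]2(C)COC(C)=O)[C@H]1CC[Zn]I
F7 | step 10 | 2-(trimethylsilyl)ethyl (2Z)-3-iodobut-2-enoate | C/C(I)=C/C(=O)OCC[Si](C)(C)C
F8 | step 10 | 2-(trimethylsilyl)ethyl (2Z)-5-[(1S,4aS,5R,8aR)-5-(acetoxymethyl)-5,8a-dimethyl-2-methylidene-6-oxodecahydronaphthalen-1-yl]-3-methylpent-2-enoate | C=C1CC[C@H]2[C@](C)(CCC(=O)[C@@]2(C)COC(C)=O)[C@H]1CC/C(C)=C\C(=O)OCC[Si](C)(C)C
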